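Follow one E.

| flask | Z | E | remark | time |
|---|---|---|---|---|
| noon | 0.29 M | 0.95 equiv | run made earlier |  |
| autumn | 0.43 M | 0.95 equiv | run made earlier |  |
| flask | 0.58 M | 0.950 equiv |  | 2.5 min |

| run | time / min | X / % |
|---|---|---|
| noon | 0.250 | 3 |
| noon | 0.417 | 7 |
| noon | 0.833 | 18 |
| noon | 1.50 | 31 |
| noon | 3.00 | 34 |
| autumn | 0.250 | 6 |
| autumn | 0.417 | 9 |
| autumn | 0.833 | 19 |
| autumn | 1.50 | 25 |
| autumn | 3.00 | 34 |

(each reading ± 2 percentage points)

- as a solid, counted per litre of solution: Z
- at the start none of Z is in solution

* how much X there is at 2.5 min, in percent of the Z charged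
* the change that raises the amount of X at 2.5 min, in percent of the Z charged most ("none" if none brings more than 2 percentage points) (elm / alder / cedar / none)
* amount of X at 2.5 min, in percent of the Z charged, after cedar

- elm: doubling the dissolution coefficient of Z, all else as stated
- alder: doubling the amount of E, all else as stated
- cedar: doubling the solubility of Z, all else as stated

You can't see where E goes in these runs, so count its arrivals. Take X as a fraction of the Z charged and divide by the equivalents of E. If you count one E to each X, that gives E's chance, the fraction of the charged E that stands as X at the asked time, or the yield on E. Average the two runs and go straight between their readings at 1.50 min and 3.00 min, and at 2.5 min the chance is 33.7 %. Multiply by 0.950 equiv and my reckoning for the new flask is 32.0 %.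

Is one number enough? At 3.00 min, noon and autumn both read 34 %, though their Z differs. At 1.50 min they stand 6 percentage points apart, more than the scatter, and the new flask's Z lies beyond both. I still commit to that figure. The chance is counted per E, so I choose alder, which adds E. No run varied solubility, so the chance gives no figure for cedar.

The forecast differs slightly from my figure: 33 %, then alder, and 34 % after cedar. “Doubling E lifts the ceiling, so alder wins.”

The flask gives 30.4 %; alder is best, adding 11 points, and cedar gives 39.2 %, above the forecast.

    Z ⇌ J, rate k1*(cs1 - [J]) while solid is left; crystals form when [J] > cs1 (solubility = 0.400 M, k = 0.0330 s⁻¹)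
    J + E → X (k = 0.0310 M⁻¹ s⁻¹)
    2 J → Q (k = 0.0140 M⁻¹ s⁻¹)
    2 E → G (k = 0.0120 M⁻¹ s⁻¹)
    Z + X → D (k = 0.0380 M⁻¹ s⁻¹)
    E → L (k = 2.80 × 10⁻⁵ s⁻¹)

At 2.50 min, 16.5 % of its own charge of E still stands in the flask. The chance in this flask comes out at 32.0 %, against your 33.7 %. Now take the neighbour flask, the same flask but with 0.380 equiv of E: your chance gives 12.8 %, but that flask gives 16.6 %, so its chance is higher, at 43.7 %.

The numbers in the tables come from a simulation on assumed constants; scatter was added.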